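**Plan**
1. Retrosynthesis: after the methyl ethers, both C3=C4 bonds are traced back to dihydrocoumarins and both O1–C2 lactone bonds to methyl propanoates. Benzene ring A is then cut at C5–C6 and C8–C8a.
2. This cut rests on the oxygen pattern of ring A. C7 and C8a carry oxygen in a meta (resorcinol) relation and the ether oxygen sits on C6, the neighbour of C7. C6–C7–C8 therefore reads as the CH2–CO–CH3 of an acetonyl ether on O5 of unit B, and C5, C4a and C8a with the chain C4–C3–C2 read as a 2-formylglutarate.
3. The ether bond O5(B)–C6(A) is thus made as an O-alkylation with chloroacetone. The C5–O bond of unit B comes from ortho-formylation and Baeyer–Villiger oxidation of isoscopoletin, where C5 is the only free position ortho to 6-OH.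
4. Forward order: both rings of unit B are bought, O5 is installed and acetonylated, and C3=C4 of unit B is saturated for the base step. Benzene ring A is grown by the (3+3) Michael–Claisen step, pyranone A closes and lactone B recloses under acid, one DDQ treatment restores both coumarins, and BBr3 frees the three phenols.
5. Stereochemistry: the target has no stereocentre and no open-chain alkene. The transient centre at C6 disappears on aromatisation.

Key step: step 8

Assumption: isoscopoletin (6-hydroxy-7-methoxycoumarin) is taken as purchasable; coumarin numbering is used for both halves, half A being the 6-aryloxy-7-hydroxy unit and unit B the 5-O-linked 6,7-dihydroxy unit.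

Step 1
Reactants: 1 isoscopoletin (6-hydroxy-7-methoxy-2H-chromen-2-one)
Product: 2 6-hydroxy-7-methoxy-2-oxo-2H-chromene-5-carbaldehyde
Conditions: HMTA, TFA, 80 °C; then 3 M aq HCl, 60 °C
Reagents that add atoms: hexamethylenetetramine, C1N2CN3CN1CN(C2)C3; water, O
Why: Duff formylation: the free 6-OH directs the HMTA-derived iminium electrophile to its only open ortho position C5 (C7 is blocked by OMe), the naphthol-like site at which 6-hydroxycoumarins are known to be substituted, and the acid hydrolysis releases the aldehyde without harming the lactone.

Step 2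
Reactants: 2 6-hydroxy-7-methoxy-2-oxo-2H-chromene-5-carbaldehyde
Product: 3 6,7-dimethoxy-2-oxo-2H-chromene-5-carbaldehyde
Conditions: MeI, K2CO3, DMF, rt
Reagents that add atoms: iodomethane, CI
Why: Williamson O-methylation of the hydrogen-bonded 6-OH is routine with MeI and K2CO3, touches neither aldehyde nor lactone, and ensures that the oxygen introduced next will be the only free phenol.

Step 3
Reactants: 3 6,7-dimethoxy-2-oxo-2H-chromene-5-carbaldehyde
Product: 5 5-hydroxy-6,7-dimethoxycoumarin, via aryl formate 4 (not isolated)
Conditions: mCPBA, CH2Cl2, 0 °C to rt; then 1 M aq HCl, THF, rt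
Reagents that add atoms: 3-chloroperoxybenzoic acid, OOC(=O)c1cccc(Cl)c1
Why: Baeyer–Villiger oxidation of an electron-rich benzaldehyde (Dakin-type outcome): with an ortho methoxy group and two ortho substituents the aryl group should migrate in the Criegee adduct, the electron-poor C3=C4 bond ignores the peracid, and the labile formate 4 is hydrolysed by dilute acid to the C5 phenol.

Step 4
Reactants: 5 5-hydroxy-6,7-dimethoxycoumarin; 6 chloroacetone
Product: 7 1-[(6,7-dimethoxy-2-oxo-2H-chromen-5-yl)oxy]propan-2-one
Conditions: K2CO3, acetone, reflux
Reagents that add atoms: none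
Why: Williamson ether synthesis with an alpha-halo ketone: the acidic, lactone-conjugated 5-phenoxide is hindered, but chloroacetone is a small and very reactive SN2 partner, and the rigid coumarin keeps O8a locked in the lactone so that only O5 can be alkylated.

Step 5
Reactants: 7 1-[(6,7-dimethoxy-2-oxo-2H-chromen-5-yl)oxy]propan-2-one
Product: 8 6,7-dimethoxy-5-(2-oxopropoxy)chroman-2-one
Conditions: H2 (3 atm), 10% Pd/C, EtOAc–AcOH, rt
Reagents that add atoms: none
Why: Catalytic hydrogenation of a coumarin to its 3,4-dihydro derivative is standard and spares the aliphatic ketone and the aryl ethers; it removes the C3=C4 Michael acceptor that the enolate carbon of step 8 could reach through a five-membered transition state, and it is done only after O5 is capped so that the now flexible chain cannot translactonise.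

Step 6
Reactants: 9 dimethyl glutarate; 10 methyl formate
Product: 11 dimethyl 2-formylpentanedioate (largely its hydroxymethylene enol)
Conditions: NaH, MeOH (cat.), THF, 0 °C to rt; then 1 M aq HCl
Reagents that add atoms: none
Why: Crossed Claisen condensation (C-formylation): methyl formate has no alpha-hydrogen and is the most electrophilic ester present, glutarate has no viable Dieckmann ring, and the product leaves the equilibrium as its stabilised sodium enolate, so one equivalent of base should hold the reaction at the monoformyl stage.

Step 7
Reactants: 11 dimethyl 2-formylpentanedioate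
Product: 12 dimethyl (E)-2-(methoxymethylene)pentanedioate
Conditions: Me2SO4, K2CO3, acetone, rt
Reagents that add atoms: dimethyl sulfate, COS(=O)(=O)OC
Why: O-alkylation of a formyl ester enolate with the hard electrophile dimethyl sulfate is the standard entry to beta-methoxyacrylates and should give mainly the E isomer, whose geometry is in any case erased in step 8.

Step 8
Reactants: 8 6,7-dimethoxy-5-(2-oxopropoxy)chroman-2-one; 12 dimethyl (E)-2-(methoxymethylene)pentanedioate
Product: 16 methyl 3-{2,4-dihydroxy-5-[3-hydroxy-5,6-dimethoxy-2-(3-methoxy-3-oxopropyl)phenoxy]phenyl}propanoate, via ring-opened phenol ester 13 (not isolated), via open-chain adduct 14 (not isolated), via cyclohexenedione 15 (not isolated)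
Conditions: 12 (1.5 equiv), NaOMe (5 equiv), MeOH–THF, Ar, 0 °C to 65 °C; then cold 1 M aq HCl
Reagents that add atoms: sodium methoxide, [Na+].[O-]C
Why: Proposed new method: methoxide first opens the aryl lactone of 8 to the phenoxide of 13, whose OCH2 carbon (future C6), the more acidic alpha position, adds to the methoxymethylene carbon of 12 (future C5) and expels methoxide to give 14; removal of the doubly activated C6–H turns 14 into a dienolate in which the C5–C4a bond can rotate, so the conjugated ester can come next to the acetyl group. The acetyl CH3 enolate (C8) then attacks that ester carbonyl (C8a) in a 6-(enolendo)-exo-trig Claisen closure to 15, which enolises at once to resorcinol 16 without any oxidant because C5 was brought in as a masked formyl carbon. The closest known reaction type is the consecutive Michael–Claisen (3+3) annulation of substituted acetones with acrylates (as in the dimedone synthesis) and its resorcinol version with ynoates or beta-alkoxyacrylates; an alpha-aryloxy ketone as the three-carbon partner is the untested element. No stereocentre is created for good, since C6 of 14 and 15 ends as an aromatic carbon. The selectivity needed is that OCH2 and not CH3 forms the first bond: under equilibrating methoxide the aryloxy-stabilised enolate is the dominant one, the site at which aryloxyacetones react in base-mediated aldol and Pfitzinger condensations, and only its adduct is withdrawn as a stabilised dienolate. O-acylation to a 2-pyranone, seven-membered Dieckmann closure onto the unit B propanoate and phenoxide exchange at the enol ether are all reversible in methoxide whereas aromatisation is not, and the saturated C3–C4 of unit B leaves no Michael acceptor for the enolate.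

Step 9
Reactants: 16 methyl 3-{2,4-dihydroxy-5-[3-hydroxy-5,6-dimethoxy-2-(3-methoxy-3-oxopropyl)phenoxy]phenyl}propanoate
Product: 17 7-hydroxy-6-[(6,7-dimethoxy-2-oxochroman-5-yl)oxy]chroman-2-one
Conditions: p-TsOH·H2O (cat.), toluene, reflux, MeOH distilled off
Reagents that add atoms: none
Why: Acid-catalysed lactonisation (intramolecular transesterification): in each half only the C8a–OH lies ortho to the propanoate chain (C7–OH of ring A is out of reach, O5 of unit B is etherified), so two six-membered aryl lactones close and removal of methanol drives the equilibrium.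

Step 10
Reactants: 17 7-hydroxy-6-[(6,7-dimethoxy-2-oxochroman-5-yl)oxy]chroman-2-one
Product: 18 7-methoxy-6-[(6,7-dimethoxy-2-oxochroman-5-yl)oxy]chroman-2-one
Conditions: MeI, K2CO3, dry acetone, 40 °C
Reagents that add atoms: iodomethane, CI
Why: Williamson methylation of the single remaining phenol under anhydrous carbonate conditions, in common use for hydroxydihydrocoumarins, shields ring A from phenol oxidation by DDQ with a group that falls in the last step together with the other two methyl ethers.

Step 11
Reactants: 18 7-methoxy-6-[(6,7-dimethoxy-2-oxochroman-5-yl)oxy]chroman-2-one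
Product: 19 6-[(6,7-dimethoxy-2-oxo-2H-chromen-5-yl)oxy]-7-methoxy-2H-chromen-2-one
Conditions: DDQ (excess), 1,4-dioxane, reflux
Reagents that add atoms: none
Why: DDQ dehydrogenation of 3,4-dihydrocoumarins: hydride abstraction from benzylic C4, activated in both halves by the 7-methoxy group para to C4a, followed by loss of H3 gives the conjugated lactone, so both pyranones should reach the coumarin level in the same flask.

Step 12
Reactants: 19 6-[(6,7-dimethoxy-2-oxo-2H-chromen-5-yl)oxy]-7-methoxy-2H-chromen-2-one
Product: 20 6-[(6,7-dihydroxy-2-oxo-2H-chromen-5-yl)oxy]-7-hydroxy-2H-chromen-2-one (CNP0197949.0)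
Conditions: BBr3 (excess), CH2Cl2, −78 °C to rt; then H2O, 0 °C
Reagents that add atoms: none
Why: Lewis-acid ether cleavage with BBr3: bromide attacks only the three methyl carbons, the diaryl ether offers no sp3 carbon and coumarin lactones are known to survive, so hydrolysis of the borates should release the catechol of unit B and the 7-OH of ring A.

**Compound list**
1 | isoscopoletin (6-hydroxy-7-methoxycoumarin) | COc1cc2oc(=O)ccc2cc1O | starting material
2 | 6-hydroxy-7-methoxy-2-oxo-2H-chromene-5-carbaldehyde | COc1cc2oc(=O)ccc2c(C=O)c1O | intermediate
3 | 6,7-dimethoxy-2-oxo-2H-chromene-5-carbaldehyde | COc1cc2oc(=O)ccc2c(C=O)c1OC | intermediate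
4 | 6,7-dimethoxy-2-oxo-2H-chromen-5-yl formate | COc1cc2oc(=O)ccc2c(OC=O)c1OC | intermediate (not isolated)
5 | 5-hydroxy-6,7-dimethoxycoumarin | COc1cc2oc(=O)ccc2c(O)c1OC | intermediate
6 | chloroacetone | CC(=O)CCl | starting material
7 | 1-[(6,7-dimethoxy-2-oxo-2H-chromen-5-yl)oxy]propan-2-one | CC(=O)COc1c(OC)c(OC)cc2oc(=O)ccc12 | intermediate
8 | 6,7-dimethoxy-5-(2-oxopropoxy)chroman-2-one | CC(=O)COc1c(OC)c(OC)cc2OC(=O)CCc12 | intermediate
9 | dimethyl glutarate | COC(=O)CCCC(=O)OC | starting material
10 | methyl formate | COC=O | starting material
11 | dimethyl 2-formylpentanedioate (racemic, enolised) | COC(=O)CCC(C=O)C(=O)OC | intermediate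
12 | dimethyl (E)-2-(methoxymethylene)pentanedioate | CO/C=C(\CCC(=O)OC)C(=O)OC | intermediate
13 | methyl 3-[6-hydroxy-3,4-dimethoxy-2-(2-oxopropoxy)phenyl]propanoate (present as sodium phenoxide) | CC(=O)COc1c(OC)c(OC)cc(O)c1CCC(=O)OC | intermediate (not isolated)
14 | dimethyl 2-{2-[3-hydroxy-5,6-dimethoxy-2-(3-methoxy-3-oxopropyl)phenoxy]-3-oxobutylidene}pentanedioate (alkene geometry and C6 configuration labile) | COC(=O)CCC(=CC(Oc1c(OC)c(OC)cc(O)c1CCC(=O)OC)C(C)=O)C(=O)OC | intermediate (not isolated)
15 | methyl 3-{3-[3-hydroxy-5,6-dimethoxy-2-(3-methoxy-3-oxopropyl)phenoxy]-4,6-dioxocyclohex-1-en-1-yl}propanoate (racemic, fleeting) | COC(=O)CCC1=CC(Oc2c(OC)c(OC)cc(O)c2CCC(=O)OC)C(=O)CC1=O | intermediate (not isolated)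
16 | methyl 3-{2,4-dihydroxy-5-[3-hydroxy-5,6-dimethoxy-2-(3-methoxy-3-oxopropyl)phenoxy]phenyl}propanoate | COC(=O)CCc1cc(Oc2c(OC)c(OC)cc(O)c2CCC(=O)OC)c(O)cc1O | intermediate
17 | 7-hydroxy-6-[(6,7-dimethoxy-2-oxochroman-5-yl)oxy]chroman-2-one | O=C1CCc2cc(Oc3c(OC)c(OC)cc4OC(=O)CCc34)c(O)cc2O1 | intermediate
18 | 7-methoxy-6-[(6,7-dimethoxy-2-oxochroman-5-yl)oxy]chroman-2-one | O=C1CCc2cc(Oc3c(OC)c(OC)cc4OC(=O)CCc34)c(OC)cc2O1 | intermediate
19 | 6-[(6,7-dimethoxy-2-oxo-2H-chromen-5-yl)oxy]-7-methoxy-2H-chromen-2-one | O=c1ccc2cc(Oc3c(OC)c(OC)cc4oc(=O)ccc34)c(OC)cc2o1 | intermediate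
20 | 6-[(6,7-dihydroxy-2-oxo-2H-chromen-5-yl)oxy]-7-hydroxy-2H-chromen-2-one | O=c1ccc2cc(Oc3c(O)c(O)cc4oc(=O)ccc34)c(O)cc2o1 | target

**Step count**
Total step count: 12.
Longest linear sequence: 10 (steps 1–5 and 8–12). Steps 6 and 7 form the side branch.

**Steps most likely to fail**

Step 8.
- What may go wrong: the first C–C bond may be made by the methyl enolate instead of the OCH2 carbon. The sluggish alpha-alkyl-beta-methoxyacrylate may be used up by methoxide-induced side reactions before it is attacked. The open-chain dienolate may also close through the alpha-carbon of the chain ester onto the ketone, with later loss of the aryloxide.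
- Fallback: the diaryl ether is made by C–O cross-coupling instead of ring construction, setting out from phenol 5. Commercial 5-bromo-2-hydroxy-4-methoxybenzaldehyde is taken with Ph3P=CHCO2Et in hot N,N-diethylaniline (Wittig olefination–lactonisation) to 6-bromo-7-methoxycoumarin F1. An Ullmann ether coupling of 5 with F1 (CuI, N,N-dimethylglycine, Cs2CO3, dioxane, 100 °C) should then give 19, where the route is rejoined before the last step.

Step 11.
- What may go wrong: the reaction may stall after the first dehydrogenation, or the electron-rich trialkoxyarene may be over-oxidised by excess DDQ at reflux.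
- Fallback: the unsaturation is introduced by enolate chemistry instead of hydride abstraction, setting out from 18. Double enolisation with LiN(SiMe3)2 in THF at −78 °C and trapping with PhSeBr should give 7-methoxy-3-(phenylselanyl)-6-{[6,7-dimethoxy-2-oxo-3-(phenylselanyl)chroman-5-yl]oxy}chroman-2-one F2. Its oxidation with H2O2 in CH2Cl2 at 0 °C triggers two selenoxide syn-eliminations and comes back to the route at 19.

Step 3.
- What may go wrong: hydride instead of aryl migration in the Criegee adduct (oxidation to the acid level), favoured by the electron-withdrawing pyranone on the same ring.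
- Fallback: O5 is brought in through a carbon–boron bond, setting out from 1.
  - Phenol-directed bromination (NBS, MeCN, 0 °C) should give 5-bromo-6-hydroxy-7-methoxycoumarin F3.
  - Methylation (MeI, K2CO3, DMF) should give 5-bromo-6,7-dimethoxycoumarin F4.
  - Miyaura borylation (B2pin2, Pd(dppf)Cl2, KOAc, dioxane, 90 °C) should give 6,7-dimethoxy-5-(4,4,5,5-tetramethyl-1,3,2-dioxaborolan-2-yl)coumarin F5.
  - Oxidation with NaBO3 in THF–H2O comes back to the route at 5.

**Further compounds**
F1 | step 8 | 6-bromo-7-methoxycoumarin | COc1cc2oc(=O)ccc2cc1Br
F2 | step 11 | 7-methoxy-3-(phenylselanyl)-6-{[6,7-dimethoxy-2-oxo-3-(phenylselanyl)chroman-5-yl]oxy}chroman-2-one (mixture of diastereomers, both centres destroyed on elimination) | O=C1C([Se]c2ccccc2)Cc2cc(Oc3c(OC)c(OC)cc4OC(=O)C([Se]c5ccccc5)Cc34)c(OC)cc2O1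
F3 | step 3 | 5-bromo-6-hydroxy-7-methoxycoumarin | COc1cc2oc(=O)ccc2c(Br)c1O
F4 | step 3 | 5-bromo-6,7-dimethoxycoumarin | COc1cc2oc(=O)ccc2c(Br)c1OC
F5 | step 3 | 6,7-dimethoxy-5-(4,4,5,5-tetramethyl-1,3,2-dioxaborolan-2-yl)coumarin | COc1cc2oc(=O)ccc2c(B3OC(C)(C)C(C)(C)O3)c1OC
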